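substrate 0.36 M; precatalyst 1.8 mM; added ligand 4.3 mM

* the form that holds most of the catalyst when 30% of the substrate are converted (precatalyst / catalyst / idle complex)
* its share of the catalyst then

    substrate + catalyst → catalyst + product (k1 = 23 M⁻¹ min⁻¹)
    precatalyst → catalyst (k2 = 0.14 min⁻¹)
    catalyst + added ligand ⇌ idle complex (K3 = 460 M⁻¹, k3 = 170 M⁻¹ min⁻¹)

Time is my way in: I sort this flask by its clocks, from fastest to slowest, and ask who is done before whom. I start with binding, and I count the whole charge of precatalyst as activated. With added ligand as charged, the share of catalyst held as idle complex is 66.4%. But each idle complex holds one added ligand. Putting that back leaves 3.10 mM of added ligand free, and the share falls to 58.8%. One more round leaves 3.24 mM and gives 59.9%. This is my bound share, the fraction of activated catalyst held as idle complex at binding equilibrium. It leaves 0.723 mM of free catalyst once activation is over.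

| Rung | Clock | The flask on this rung |
|---|---|---|
| Binding, with added ligand as charged | 0.909 min | catalyst and added ligand come to equilibrium with idle complex |
| Activation of precatalyst | 7.14 min | free catalyst climbs to its plateau |
| Turnover at that free catalyst | 60.2 min | substrate decays pseudo-first-order |

Binding is faster than activation, and activation is faster than turnover. So in this flask binding keeps pace with activation, and substrate then decays at a steady free catalyst. Adding the activation lag to the turnover time, I reckon the conversion asked at 28.6 min. By then precatalyst keeps 1.82% of the charge. My answer for this flask is idle complex, an off-cycle form, with a share of 58.8%.

The forecast gives idle complex at 59%, on the ground that “the ligand holds much of the activated catalyst”.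

The flask reaches that conversion after 0.460 h and then holds 58.5% of its catalyst as idle complex.

The bound share also reckons added ligand: with the charged catalyst split by it, 74.9% of the added ligand stays free. After 2.50 h the flask holds added ligand at 75.0% of its charge.

All constants were drawn at random within sensible limits; no experiment stands behind them.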